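**Strategy.** With clerodane locants (C1 = ring A carbinol CH, C10 = ring-fusion CH, C5 = ring-fusion C–CH3, C9 = side-chain-bearing quaternary carbon, C8 = C(CH3)OH), the trans-decalin is opened across C1–C10 and C8–C9 to an acyclic keto-aldehyde enoate carrying only C5, C6 and C7 as stereocentres. A SmI2 ketyl–olefin cyclisation/aldol cascade exploits the contiguous array O–C1–C10–C9–C8–O: the C1 ketyl closes ring A on C10 of the C9=C10 enoate, and the C9 samarium enolate then closes ring B on the C8 methyl ketone, so C1, C10, C9 and C8 are set in one operation by relay from C5. C5 comes from a Sharpless epoxidation/1,2-shift; side chain and esters follow.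

Key step: step 14

Remark: decalin compounds are named with clerodane locants (C4 = C=CH2, C6 = C–OAc, C7 = C–O-isobutyrate, C11/C12 = side-chain alkene); the SMILES define each structure.
Assumption: the siloxymethyl 1,2-shift of step 6 is taken to occur anti to the breaking C–O bond (inversion at the migration terminus); this fixes D-(−)-diethyl tartrate in step 4.

Step 1
Reactants: 1 6-methylhept-5-en-2-one
Product: 2 N'-(6-methylhept-5-en-2-ylidene)-2,4,6-triisopropylbenzenesulfonohydrazide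
Conditions: 2,4,6-triisopropylbenzenesulfonyl hydrazide (1.0 equiv), MeOH, cat. HCl, rt
Reagents that add atoms: 2,4,6-triisopropylbenzenesulfonyl hydrazide, CC(C)c1cc(C(C)C)c(S(=O)(=O)NN)c(C(C)C)c1
Why: Acid-catalysed hydrazone formation from a methyl ketone provides the substrate for a Shapiro reaction.

Step 2
Reactants: 2 N'-(6-methylhept-5-en-2-ylidene)-2,4,6-triisopropylbenzenesulfonohydrazide; 3 ethyl but-2-ynoate
Product: 6 ethyl (2E)-3,8-dimethyl-4-methylidenenona-2,7-dienoate, via 6-methylhepta-1,5-dien-2-yllithium 4 (not isolated), via lithium bis(6-methylhepta-1,5-dien-2-yl)cuprate 5 (not isolated)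
Conditions: n-BuLi (2.1 equiv per 2), THF, −78 → 0 °C; CuI (0.5 equiv per 2), −40 °C; 3, −78 °C; sat. aq. NH4Cl at −78 °C
Reagents that add atoms: none
Why: In the Shapiro reaction double deprotonation at the less substituted α-methyl group and loss of sulfinate and N2 give the 2-lithio-1-alkene regioselectively, and its Gilman cuprate adds syn across the alkynoate (carbocupration), so cold protonation gives the (E)-dienoate.

Step 3
Reactants: 6 ethyl (2E)-3,8-dimethyl-4-methylidenenona-2,7-dienoate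
Product: 7 (2E)-3,8-dimethyl-4-methylidenenona-2,7-dien-1-ol
Conditions: iBu2AlH (2.2 equiv), CH2Cl2, −78 °C; Rochelle salt
Reagents that add atoms: none
Why: 1,2-Reduction of the conjugated ester by iBu2AlH gives the allylic alcohol and leaves the alkenes untouched.

Step 4
Reactants: 7 (2E)-3,8-dimethyl-4-methylidenenona-2,7-dien-1-ol
Product: 8 [(2R,3R)-3-methyl-3-(6-methylhepta-1,5-dien-2-yl)oxiran-2-yl]methanol
Conditions: Ti(OiPr)4 (10 mol%), D-(−)-diethyl tartrate (12 mol%), t-BuOOH (2 equiv), 4 Å molecular sieves, CH2Cl2, −20 °C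
Reagents that add atoms: tert-butyl hydroperoxide, CC(C)(C)OO
Why: Sharpless asymmetric epoxidation oxidises only the allylic-alcohol double bond, and D-(−)-tartrate delivers oxygen to the face that gives the (2R,3R)-epoxide (the sense known for geraniol), which sets the one catalyst-derived stereocentre that later becomes C5.

Step 5
Reactants: 8 [(2R,3R)-3-methyl-3-(6-methylhepta-1,5-dien-2-yl)oxiran-2-yl]methanol
Product: 9 tert-butyl(dimethyl){[(2R,3R)-3-methyl-3-(6-methylhepta-1,5-dien-2-yl)oxiran-2-yl]methoxy}silane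
Conditions: TBSCl, imidazole, DMF, 0 °C → rt
Reagents that add atoms: tert-butyldimethylsilyl chloride, CC(C)(C)[Si](C)(C)Cl
Why: Standard silylation of the primary alcohol turns the hydroxymethyl group into the siloxymethyl group that migrates in the next step.

Step 6
Reactants: 9 tert-butyl(dimethyl){[(2R,3R)-3-methyl-3-(6-methylhepta-1,5-dien-2-yl)oxiran-2-yl]methoxy}silane
Product: 10 (2R)-2-({[tert-butyl(dimethyl)silyl]oxy}methyl)-2,7-dimethyl-3-methylideneoct-6-enal
Conditions: MeAl(OAr)2 (Ar = 4-bromo-2,6-di-tert-butylphenyl; 20 mol%), CH2Cl2, −78 → −40 °C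
Reagents that add atoms: none
Why: In this Lewis-acid-promoted epoxy silyl ether to β-siloxy aldehyde rearrangement (semipinacol-type 1,2-shift) the bulky aluminium phenoxide ionises the tertiary allylic C–O bond and the siloxymethyl group migrates anti to it, converting the epoxide stereocentre into the all-carbon quaternary centre C5.

Step 7
Reactants: 10 (2R)-2-({[tert-butyl(dimethyl)silyl]oxy}methyl)-2,7-dimethyl-3-methylideneoct-6-enal; 11 ethyl 2-(triphenylphosphoranylidene)propanoate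
Product: 12 ethyl (2E,4R)-4-({[tert-butyl(dimethyl)silyl]oxy}methyl)-2,4,9-trimethyl-5-methylidenedeca-2,8-dienoate
Conditions: toluene, 90 °C
Reagents that add atoms: none
Why: Wittig olefination with the stabilised α-methyl ylide gives the trisubstituted (E)-enoate (the C9=C10 radical acceptor), and the non-enolisable α-quaternary aldehyde tolerates the heating its hindrance demands.

Step 8
Reactants: 12 ethyl (2E,4R)-4-({[tert-butyl(dimethyl)silyl]oxy}methyl)-2,4,9-trimethyl-5-methylidenedeca-2,8-dienoate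
Product: 13 ethyl (2E,4R)-4-(hydroxymethyl)-2,4,9-trimethyl-5-methylidenedeca-2,8-dienoate
Conditions: Bu4NF, THF, 0 °C → rt
Reagents that add atoms: none
Why: Fluoride cleaves the primary silyl ether, and the freed alcohol cannot lactonise onto the (E)-configured ester.

Step 9
Reactants: 13 ethyl (2E,4R)-4-(hydroxymethyl)-2,4,9-trimethyl-5-methylidenedeca-2,8-dienoate
Product: 14 ethyl (2E,4R)-4-formyl-2,4,9-trimethyl-5-methylidenedeca-2,8-dienoate
Conditions: Dess–Martin periodinane, NaHCO3, CH2Cl2, 0 °C → rt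
Reagents that add atoms: none
Why: Dess–Martin oxidation gives the neopentyl aldehyde (C6), which has no α-hydrogen and so cannot epimerise or conjugate.

Step 10
Reactants: 14 ethyl (2E,4R)-4-formyl-2,4,9-trimethyl-5-methylidenedeca-2,8-dienoate; 15 3-(methoxymethoxy)prop-1-ene
Product: 17 ethyl (2E,4R)-4-[(1R,2R)-1-hydroxy-2-(methoxymethoxy)but-3-en-1-yl]-2,4,9-trimethyl-5-methylidenedeca-2,8-dienoate, via (Z)-3-(methoxymethoxy)allyl-diisopinocampheylborane 16 (not isolated)
Conditions: 15, s-BuLi, THF, −78 °C; (−)-Ipc2BOMe; BF3·OEt2; then 14, −78 → −40 °C; NaOH, H2O2, 0 °C → rt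
Reagents that add atoms: none
Why: In the Brown γ-alkoxyallylboration the (Z)-γ-alkoxyallylborane reacts through a chair Zimmerman–Traxler transition state to give the syn 1,2-diol monoether, and the isopinocampheyl groups derived from (+)-α-pinene direct attack to the Si face of the aldehyde, so C6 and C7 are set by reagent control.

Step 11
Reactants: 17 ethyl (2E,4R)-4-[(1R,2R)-1-hydroxy-2-(methoxymethoxy)but-3-en-1-yl]-2,4,9-trimethyl-5-methylidenedeca-2,8-dienoate
Product: 18 ethyl (2E,4R)-4-[(1R,2R)-1-[(4-methoxyphenyl)methoxy]-2-(methoxymethoxy)but-3-en-1-yl]-2,4,9-trimethyl-5-methylidenedeca-2,8-dienoate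
Conditions: NaH, 4-methoxybenzyl chloride, Bu4NI (cat.), DMF, 0 °C → rt
Reagents that add atoms: 4-methoxybenzyl chloride, COc1ccc(CCl)cc1
Why: Williamson etherification protects C6–OH with a group orthogonal to the C7 acetal and to silyl ethers, and the alkoxide cannot reach the (E)-ester or undergo a favourable conjugate addition.

Step 12
Reactants: 18 ethyl (2E,4R)-4-[(1R,2R)-1-[(4-methoxyphenyl)methoxy]-2-(methoxymethoxy)but-3-en-1-yl]-2,4,9-trimethyl-5-methylidenedeca-2,8-dienoate
Product: 19 ethyl (2E,4R)-4-[(1R,2S)-1-[(4-methoxyphenyl)methoxy]-2-(methoxymethoxy)-3-oxobutyl]-2,4,9-trimethyl-5-methylidenedeca-2,8-dienoate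
Conditions: PdCl2(quinox) (5 mol%; quinox = 2-(4,5-dihydrooxazol-2-yl)quinoline), AgSbF6 (12 mol%), aq. t-BuOOH, CH2Cl2, 0 °C → rt
Reagents that add atoms: tert-butyl hydroperoxide, CC(C)(C)OO
Why: The peroxide-mediated Wacker oxidation converts only the monosubstituted alkene into the C8 methyl ketone with Markovnikov selectivity even next to the allylic ether, while the 1,1-disubstituted, trisubstituted and conjugated alkenes are inert.

Step 13
Reactants: 19 ethyl (2E,4R)-4-[(1R,2S)-1-[(4-methoxyphenyl)methoxy]-2-(methoxymethoxy)-3-oxobutyl]-2,4,9-trimethyl-5-methylidenedeca-2,8-dienoate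
Product: 21 ethyl (2E,4R)-4-[(1R,2S)-1-[(4-methoxyphenyl)methoxy]-2-(methoxymethoxy)-3-oxobutyl]-2,4-dimethyl-5-methylidene-8-oxooct-2-enoate, via 8,9-epoxide 20 (not isolated)
Conditions: mCPBA (1.05 equiv), NaHCO3, CH2Cl2, −10 °C; then H5IO6 (1.5 equiv), THF/H2O, 0 °C
Reagents that add atoms: 3-chloroperoxybenzoic acid, O=C(OO)c1cccc(Cl)c1
Why: The electron-rich trisubstituted alkene is epoxidised much faster than the hindered 1,1-disubstituted alkene or the enoate, and periodic acid cleaves the epoxide to the C1 aldehyde and acetone.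

Step 14
Reactants: 21 ethyl (2E,4R)-4-[(1R,2S)-1-[(4-methoxyphenyl)methoxy]-2-(methoxymethoxy)-3-oxobutyl]-2,4-dimethyl-5-methylidene-8-oxooct-2-enoate
Product: 23 ethyl (1R,5R,6R,7S,8R,9R,10S)-1,8-dihydroxy-6-[(4-methoxyphenyl)methoxy]-7-(methoxymethoxy)-5,8,9-trimethyl-4-methylidene-trans-decalin-9-carboxylate, via ring A samarium alkoxide enolate 22 (not isolated)
Conditions: SmI2 (2.3 equiv, 0.1 M in THF, slow addition), t-BuOH (3 equiv), THF, −78 → −30 °C; sat. aq. NH4Cl
Reagents that add atoms: none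
Why: Single-electron transfer from SmI2 to the aldehyde gives the C1 ketyl radical anion, which adds 6-exo-trig to C10 (the β-carbon of the enoate) to close ring A; a second electron turns the C9 radical into a trivalent samarium ester enolate, which closes ring B by a 6-(enolexo)-exo-trig aldol addition to the C8 methyl ketone. The closest known reaction type is the SmI2-mediated ketyl–olefin radical cyclisation/aldol cascade of aldehyde-tethered enoates. Ring A should form through a chair transition state in which the ketyl oxygen on C1 and the enoate on C10 are equatorial and anti, and in which the small C5 methyl rather than the branched C6 chain is axial (this also relieves A(1,3) strain with the C9 methyl), so C1 and C10 are relayed from C5. Because ring B does not yet exist, both future ring B bonds at C5 and C10 sit equatorial on ring A and the second closure can only give the trans-decalin. In the aldol the enolate lies in the plane of C10–H (A(1,3) strain), C8 approaches from the C5 side with the bulky enolate carbon C11 equatorial and the C9 methyl axial, and the ketone methyl takes the equatorial site anti to C6 with the nucleophile anti to the C7–O bond, which sets C9 and C8. The step needs the aldehyde to be reduced before the chelating α-alkoxy ketone, which the higher reducibility of the aldehyde, slow addition of SmI2 at −78 °C and fast 6-exo capture are expected to secure.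

Step 15
Reactants: 23 ethyl (1R,5R,6R,7S,8R,9R,10S)-1,8-dihydroxy-6-[(4-methoxyphenyl)methoxy]-7-(methoxymethoxy)-5,8,9-trimethyl-4-methylidene-trans-decalin-9-carboxylate
Product: 24 1-O-tert-butyldimethylsilyl ether of 23
Conditions: TBSOTf (1.2 equiv), 2,6-lutidine, CH2Cl2, −78 °C
Reagents that add atoms: tert-butyldimethylsilyl triflate, CC(C)(C)[Si](C)(C)OS(=O)(=O)C(F)(F)F
Why: At −78 °C the silyl triflate should react with the secondary equatorial C1–OH and not with the hindered axial tertiary C8–OH.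

Step 16
Reactants: 24 1-O-tert-butyldimethylsilyl ether of 23
Product: 25 (1R,5R,6R,7S,8R,9S,10S)-1-[tert-butyl(dimethyl)silyl]oxy-9-(hydroxymethyl)-6-[(4-methoxyphenyl)methoxy]-7-(methoxymethoxy)-5,8,9-trimethyl-4-methylidene-trans-decalin-8-ol
Conditions: iBu2AlH (4 equiv), CH2Cl2, −78 → 0 °C; Rochelle salt
Reagents that add atoms: none
Why: Excess aluminium hydride reduces the hindered ester to the neopentyl primary alcohol C11, while silyl, benzyl and acetal ethers are inert.

Step 17
Reactants: 25 (1R,5R,6R,7S,8R,9S,10S)-1-[tert-butyl(dimethyl)silyl]oxy-9-(hydroxymethyl)-6-[(4-methoxyphenyl)methoxy]-7-(methoxymethoxy)-5,8,9-trimethyl-4-methylidene-trans-decalin-8-ol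
Product: 26 (1R,5R,6R,7S,8R,9R,10S)-1-[tert-butyl(dimethyl)silyl]oxy-8-hydroxy-6-[(4-methoxyphenyl)methoxy]-7-(methoxymethoxy)-5,8,9-trimethyl-4-methylidene-trans-decalin-9-carbaldehyde
Conditions: Dess–Martin periodinane, NaHCO3, CH2Cl2, 0 °C
Reagents that add atoms: none
Why: Dess–Martin oxidation touches only the primary alcohol, and its buffered neutral conditions avoid retro-aldol cleavage of the β-hydroxy aldehyde.

Step 18
Reactants: 26 (1R,5R,6R,7S,8R,9R,10S)-1-[tert-butyl(dimethyl)silyl]oxy-8-hydroxy-6-[(4-methoxyphenyl)methoxy]-7-(methoxymethoxy)-5,8,9-trimethyl-4-methylidene-trans-decalin-9-carbaldehyde; 27 2-(dichloromethyl)-4,4,5,5-tetramethyl-1,3,2-dioxaborolane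
Product: 28 (1R,5R,6R,7S,8R,9R,10S)-1-[tert-butyl(dimethyl)silyl]oxy-6-[(4-methoxyphenyl)methoxy]-7-(methoxymethoxy)-5,8,9-trimethyl-4-methylidene-9-[(E)-2-(4,4,5,5-tetramethyl-1,3,2-dioxaborolan-2-yl)ethenyl]-trans-decalin-8-ol
Conditions: CrCl2 (8 equiv), 27 (2 equiv), LiI (4 equiv), THF, rt
Reagents that add atoms: none
Why: In the Takai–Utimoto olefination (boron variant) a geminal dichromium reagent adds to the aldehyde and eliminates to the (E)-alkenylboronate under non-basic conditions that the free tertiary alcohol tolerates.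

Step 19
Reactants: 28 (E)-alkenylboronate; 29 4-bromofuran-2(5H)-one
Product: 30 4-[(E)-2-[(1R,5R,6R,7S,8R,9R,10S)-1-[tert-butyl(dimethyl)silyl]oxy-8-hydroxy-6-[(4-methoxyphenyl)methoxy]-7-(methoxymethoxy)-5,8,9-trimethyl-4-methylidene-trans-decalin-9-yl]ethenyl]furan-2(5H)-one
Conditions: 29 (1.5 equiv), Pd(PPh3)4 (5 mol%), K3PO4 (3 equiv), THF/H2O, 50 °C
Reagents that add atoms: none
Why: Suzuki–Miyaura coupling of the alkenylboronate with the β-bromobutenolide proceeds with retention of the E geometry and builds the dienyl butenolide under mildly basic conditions.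

Step 20
Reactants: 30 dienyl butenolide with C6–OPMB
Product: 31 6-alcohol (C1–OTBS, C7–OMOM, C8–OH)
Conditions: DDQ (1.5 equiv), CH2Cl2/pH 7 buffer, 0 °C → rt
Reagents that add atoms: none
Why: Oxidative removal of the 4-methoxybenzyl ether by DDQ frees only C6–OH and leaves the electron-poor diene, silyl ether and acetal untouched.

Step 21
Reactants: 31 6-alcohol
Product: 32 6-acetate
Conditions: Ac2O, DMAP, pyridine, rt → 40 °C
Reagents that add atoms: acetic anhydride, CC(=O)OC(C)=O
Why: DMAP-catalysed acetylation esterifies the hindered secondary C6–OH, while the axial tertiary C8–OH is too hindered to react.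

Step 22
Reactants: 32 6-acetate
Product: 33 6-acetate 7-alcohol
Conditions: ZnBr2 (1 equiv), n-PrSH (3 equiv), CH2Cl2, 0 °C
Reagents that add atoms: none
Why: Lewis acid/thiol cleavage of the methoxymethyl ether is fast and mild, the thiol traps the formaldehyde unit so that no methylene acetal forms with C8–OH, and the silyl ether, acetate and butenolide should survive.

Step 23
Reactants: 33 6-acetate 7-alcohol
Product: 34 1-O-tert-butyldimethylsilyl ether of the target
Conditions: isobutyryl chloride, DMAP (cat.), pyridine, CH2Cl2, 0 °C → rt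
Reagents that add atoms: isobutyryl chloride, CC(C)C(Cl)=O
Why: Acylation with the acid chloride esterifies the only free secondary hydroxyl (C7), the tertiary C8–OH again being unreactive.

Step 24
Reactants: 34 1-O-tert-butyldimethylsilyl ether of the target
Product: 35 CNP0215764.1
Conditions: HF·pyridine, pyridine/THF, 0 °C → rt
Reagents that add atoms: none
Why: Buffered fluoride removes the secondary silyl ether without acyl migration or opening of the base-sensitive butenolide.

**Compound list**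
1 | 6-methylhept-5-en-2-one | CC(=O)CCC=C(C)C | starting material
2 | N'-(6-methylhept-5-en-2-ylidene)-2,4,6-triisopropylbenzenesulfonohydrazide | CC(C)=CCCC(C)=NNS(=O)(=O)c1c(C(C)C)cc(C(C)C)cc1C(C)C | intermediate
3 | ethyl but-2-ynoate | CC#CC(=O)OCC | starting material
4 | 6-methylhepta-1,5-dien-2-yllithium (not isolated) | [Li]C(=C)CCC=C(C)C | intermediate
5 | lithium bis(6-methylhepta-1,5-dien-2-yl)cuprate (not isolated) | [Li+].C=C(CCC=C(C)C)[Cu-]C(=C)CCC=C(C)C | intermediate
6 | ethyl (2E)-3,8-dimethyl-4-methylidenenona-2,7-dienoate | CCOC(=O)/C=C(\C)C(=C)CCC=C(C)C | intermediate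
7 | (2E)-3,8-dimethyl-4-methylidenenona-2,7-dien-1-ol | OC/C=C(\C)C(=C)CCC=C(C)C | intermediate
8 | [(2R,3R)-3-methyl-3-(6-methylhepta-1,5-dien-2-yl)oxiran-2-yl]methanol | OC[C@H]1O[C@]1(C)C(=C)CCC=C(C)C | intermediate
9 | tert-butyl(dimethyl){[(2R,3R)-3-methyl-3-(6-methylhepta-1,5-dien-2-yl)oxiran-2-yl]methoxy}silane | CC(C)(C)[Si](C)(C)OC[C@H]1O[C@]1(C)C(=C)CCC=C(C)C | intermediate
10 | (2R)-2-({[tert-butyl(dimethyl)silyl]oxy}methyl)-2,7-dimethyl-3-methylideneoct-6-enal | O=C[C@@](C)(CO[Si](C)(C)C(C)(C)C)C(=C)CCC=C(C)C | intermediate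
11 | ethyl 2-(triphenylphosphoranylidene)propanoate | CCOC(=O)C(C)=P(c1ccccc1)(c1ccccc1)c1ccccc1 | starting material
12 | ethyl (2E,4R)-4-({[tert-butyl(dimethyl)silyl]oxy}methyl)-2,4,9-trimethyl-5-methylidenedeca-2,8-dienoate | CCOC(=O)/C(C)=C/[C@@](C)(CO[Si](C)(C)C(C)(C)C)C(=C)CCC=C(C)C | intermediate
13 | ethyl (2E,4R)-4-(hydroxymethyl)-2,4,9-trimethyl-5-methylidenedeca-2,8-dienoate | CCOC(=O)/C(C)=C/[C@@](C)(CO)C(=C)CCC=C(C)C | intermediate
14 | ethyl (2E,4R)-4-formyl-2,4,9-trimethyl-5-methylidenedeca-2,8-dienoate | CCOC(=O)/C(C)=C/[C@@](C)(C=O)C(=C)CCC=C(C)C | intermediate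
15 | 3-(methoxymethoxy)prop-1-ene | C=CCOCOC | starting material
16 | (Z)-3-(methoxymethoxy)allyl-diisopinocampheylborane, isopinocampheyl groups from (+)-α-pinene (not isolated) | COCO/C=C\CB([C@@H]1C[C@@H]2C[C@H]([C@H]1C)C2(C)C)[C@@H]1C[C@@H]2C[C@H]([C@H]1C)C2(C)C | intermediate
17 | ethyl (2E,4R)-4-[(1R,2R)-1-hydroxy-2-(methoxymethoxy)but-3-en-1-yl]-2,4,9-trimethyl-5-methylidenedeca-2,8-dienoate | CCOC(=O)/C(C)=C/[C@@](C)([C@@H](O)[C@H](OCOC)C=C)C(=C)CCC=C(C)C | intermediate
18 | ethyl (2E,4R)-4-[(1R,2R)-1-[(4-methoxyphenyl)methoxy]-2-(methoxymethoxy)but-3-en-1-yl]-2,4,9-trimethyl-5-methylidenedeca-2,8-dienoate | CCOC(=O)/C(C)=C/[C@@](C)([C@@H](OCc1ccc(OC)cc1)[C@H](OCOC)C=C)C(=C)CCC=C(C)C | intermediate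
19 | ethyl (2E,4R)-4-[(1R,2S)-1-[(4-methoxyphenyl)methoxy]-2-(methoxymethoxy)-3-oxobutyl]-2,4,9-trimethyl-5-methylidenedeca-2,8-dienoate | CCOC(=O)/C(C)=C/[C@@](C)([C@@H](OCc1ccc(OC)cc1)[C@H](OCOC)C(C)=O)C(=C)CCC=C(C)C | intermediate
20 | 8,9-epoxide of 19, both epimers at the new epoxide carbon (not isolated) | CCOC(=O)/C(C)=C/[C@@](C)([C@@H](OCc1ccc(OC)cc1)[C@H](OCOC)C(C)=O)C(=C)CCC1OC1(C)C | intermediate
21 | ethyl (2E,4R)-4-[(1R,2S)-1-[(4-methoxyphenyl)methoxy]-2-(methoxymethoxy)-3-oxobutyl]-2,4-dimethyl-5-methylidene-8-oxooct-2-enoate | CCOC(=O)/C(C)=C/[C@@](C)([C@@H](OCc1ccc(OC)cc1)[C@H](OCOC)C(C)=O)C(=C)CCC=O | intermediate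
22 | ring A samarium alkoxide enolate: C1–C10 bond formed, C1–O–SmI2, C9=C11(OEt)O–SmI2, C8 ketone still open (not isolated) | C=C1CC[C@@H](O[Sm](I)I)[C@H](C(C)=C(OCC)O[Sm](I)I)[C@@]1(C)[C@@H](OCc1ccc(OC)cc1)[C@H](OCOC)C(C)=O | intermediate
23 | ethyl (1R,5R,6R,7S,8R,9R,10S)-1,8-dihydroxy-6-[(4-methoxyphenyl)methoxy]-7-(methoxymethoxy)-5,8,9-trimethyl-4-methylidene-trans-decalin-9-carboxylate | C=C1CC[C@@H](O)[C@H]2[C@@]1(C)[C@@H](OCc1ccc(OC)cc1)[C@H](OCOC)[C@](C)(O)[C@]2(C)C(=O)OCC | intermediate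
24 | 1-O-tert-butyldimethylsilyl ether of 23 | C=C1CC[C@@H](O[Si](C)(C)C(C)(C)C)[C@H]2[C@@]1(C)[C@@H](OCc1ccc(OC)cc1)[C@H](OCOC)[C@](C)(O)[C@]2(C)C(=O)OCC | intermediate
25 | (9S)-9-hydroxymethyl diol (C1–OTBS, C6–OPMB, C7–OMOM, C8–OH) | C=C1CC[C@@H](O[Si](C)(C)C(C)(C)C)[C@H]2[C@@]1(C)[C@@H](OCc1ccc(OC)cc1)[C@H](OCOC)[C@](C)(O)[C@]2(C)CO | intermediate
26 | (9R)-9-carbaldehyde (C1–OTBS, C6–OPMB, C7–OMOM, C8–OH) | C=C1CC[C@@H](O[Si](C)(C)C(C)(C)C)[C@H]2[C@@]1(C)[C@@H](OCc1ccc(OC)cc1)[C@H](OCOC)[C@](C)(O)[C@]2(C)C=O | intermediate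
27 | 2-(dichloromethyl)-4,4,5,5-tetramethyl-1,3,2-dioxaborolane | ClC(Cl)B1OC(C)(C)C(C)(C)O1 | starting material
28 | (E)-alkenylboronate (C9–CH=CH–Bpin; C1–OTBS, C6–OPMB, C7–OMOM, C8–OH) | C=C1CC[C@@H](O[Si](C)(C)C(C)(C)C)[C@H]2[C@@]1(C)[C@@H](OCc1ccc(OC)cc1)[C@H](OCOC)[C@](C)(O)[C@]2(C)/C=C/B1OC(C)(C)C(C)(C)O1 | intermediate
29 | 4-bromofuran-2(5H)-one | BrC1=CC(=O)OC1 | starting material
30 | dienyl butenolide (C1–OTBS, C6–OPMB, C7–OMOM, C8–OH) | C=C1CC[C@@H](O[Si](C)(C)C(C)(C)C)[C@H]2[C@@]1(C)[C@@H](OCc1ccc(OC)cc1)[C@H](OCOC)[C@](C)(O)[C@]2(C)/C=C/C1=CC(=O)OC1 | intermediate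
31 | 6-alcohol (C1–OTBS, C7–OMOM, C8–OH) | C=C1CC[C@@H](O[Si](C)(C)C(C)(C)C)[C@H]2[C@@]1(C)[C@@H](O)[C@H](OCOC)[C@](C)(O)[C@]2(C)/C=C/C1=CC(=O)OC1 | intermediate
32 | 6-acetate (C1–OTBS, C7–OMOM, C8–OH) | C=C1CC[C@@H](O[Si](C)(C)C(C)(C)C)[C@H]2[C@@]1(C)[C@@H](OC(C)=O)[C@H](OCOC)[C@](C)(O)[C@]2(C)/C=C/C1=CC(=O)OC1 | intermediate
33 | 6-acetate 7-alcohol (C1–OTBS, C8–OH) | C=C1CC[C@@H](O[Si](C)(C)C(C)(C)C)[C@H]2[C@@]1(C)[C@@H](OC(C)=O)[C@H](O)[C@](C)(O)[C@]2(C)/C=C/C1=CC(=O)OC1 | intermediate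
34 | 1-O-tert-butyldimethylsilyl ether of the target | C=C1CC[C@@H](O[Si](C)(C)C(C)(C)C)[C@H]2[C@@]1(C)[C@@H](OC(C)=O)[C@H](OC(=O)C(C)C)[C@](C)(O)[C@]2(C)/C=C/C1=CC(=O)OC1 | intermediate
35 | CNP0215764.1, (1R,5R,6R,7S,8R,9R,10S)-6-acetoxy-1,8-dihydroxy-7-(isobutyryloxy)-clerodane-type 11E-dienyl butenolide | C=C1CC[C@@H](O)[C@H]2[C@@]1(C)[C@@H](OC(C)=O)[C@H](OC(=O)C(C)C)[C@](C)(O)[C@]2(C)/C=C/C1=CC(=O)OC1 | target

**Total step count:** 24. **Longest linear sequence:** 24 steps (from 6-methylhept-5-en-2-one).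

**Steps most likely to fail**

Step 14. Electron transfer to the chelating α-alkoxy ketone may compete with ketyl formation at the aldehyde and cause reductive loss of the C7 oxygen. The samarium enolate may also be protonated before the aldol, or the congested C8–C9 bond may reopen by retro-aldol. The fallback sets out from 18 and comes back at 24. Epoxidation and periodic acid cleavage of the prenyl terminus of 18, as in step 13, would give the vinyl aldehyde F1, which has no reducible ketone. SmI2 with t-BuOH then performs only the ketyl–olefin cyclisation with protonation of the enolate, giving the ring A hydroxy ester F2 as C9 epimers. TBSOTf and 2,6-lutidine give the silyl ether F3. LDA followed by CBr4 gives the tertiary α-bromo ester F4. Wacker oxidation as in step 12 gives the bromo keto ester F5. SmI2 at −78 °C reduces the C–Br bond much faster than any carbonyl group, and the enolate so formed closes ring B by an intramolecular Reformatsky aldol addition to give 24.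

Step 6. Ionisation to a free allyl cation may erode the enantiopurity transferred from the epoxide. The fallback sets out from 10 of insufficient enantiopurity and comes back at 13. NaBH4 reduction would give the mono-silyl diol F6, and Bu4NF the prochiral diol F7. A lipase (hydrolase class; Candida rugosa lipase, 1-ethoxyvinyl furan-2-carboxylate as acyl donor), selected to acylate the hydroxymethyl arm that becomes C6, desymmetrises F7 to the monoester F8 whatever the optical purity of 10. Dess–Martin oxidation gives the aldehyde F9, Wittig reaction with 11 gives the enoate F10, and K2CO3 in ethanol removes the furoate to give 13.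

Step 18. Addition of the gem-dichromium reagent to the neopentyl aldehyde, flanked by two fully substituted carbons, may be slow, and the chromium Lewis acid may promote retro-aldol fragmentation. The fallback sets out from 26 and comes back at 30. Non-basic methylenation (Zn, CH2Br2, TiCl4) would give the terminal alkene F11, and a Heck reaction with 29 (Pd(OAc)2, P(o-tolyl)3, Et3N, MeCN, 80 °C) gives the (E)-dienyl butenolide 30 directly.

**Further compounds**
F1 | step 14 | ethyl (2E,4R)-4-[(1R,2R)-1-[(4-methoxyphenyl)methoxy]-2-(methoxymethoxy)but-3-en-1-yl]-2,4-dimethyl-5-methylidene-8-oxooct-2-enoate | CCOC(=O)/C(C)=C/[C@@](C)([C@@H](OCc1ccc(OC)cc1)[C@H](OCOC)C=C)C(=C)CCC=O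
F2 | step 14 | ring A hydroxy ester (C1–OH, C9–H epimers, C8 vinyl) | C=C1CC[C@@H](O)[C@H](C(C)C(=O)OCC)[C@@]1(C)[C@@H](OCc1ccc(OC)cc1)[C@H](OCOC)C=C
F3 | step 14 | 1-O-tert-butyldimethylsilyl ether of F2 | C=C1CC[C@@H](O[Si](C)(C)C(C)(C)C)[C@H](C(C)C(=O)OCC)[C@@]1(C)[C@@H](OCc1ccc(OC)cc1)[C@H](OCOC)C=C
F4 | step 14 | tertiary α-bromo ester of F3 | C=C1CC[C@@H](O[Si](C)(C)C(C)(C)C)[C@H](C(C)(Br)C(=O)OCC)[C@@]1(C)[C@@H](OCc1ccc(OC)cc1)[C@H](OCOC)C=C
F5 | step 14 | bromo keto ester (C8 methyl ketone) | C=C1CC[C@@H](O[Si](C)(C)C(C)(C)C)[C@H](C(C)(Br)C(=O)OCC)[C@@]1(C)[C@@H](OCc1ccc(OC)cc1)[C@H](OCOC)C(C)=O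
F6 | step 6 | 2-({[tert-butyl(dimethyl)silyl]oxy}methyl)-2,7-dimethyl-3-methylideneoct-6-en-1-ol | OCC(C)(CO[Si](C)(C)C(C)(C)C)C(=C)CCC=C(C)C
F7 | step 6 | 2-methyl-2-(6-methylhepta-1,5-dien-2-yl)propane-1,3-diol | OCC(C)(CO)C(=C)CCC=C(C)C
F8 | step 6 | [(2S)-2-(hydroxymethyl)-2,7-dimethyl-3-methylideneoct-6-en-1-yl] furan-2-carboxylate | OC[C@@](C)(COC(=O)c1ccco1)C(=C)CCC=C(C)C
F9 | step 6 | [(2R)-2-formyl-2,7-dimethyl-3-methylideneoct-6-en-1-yl] furan-2-carboxylate | O=C[C@@](C)(COC(=O)c1ccco1)C(=C)CCC=C(C)C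
F10 | step 6 | ethyl (2E,4R)-4-[(furan-2-carbonyloxy)methyl]-2,4,9-trimethyl-5-methylidenedeca-2,8-dienoate | CCOC(=O)/C(C)=C/[C@@](C)(COC(=O)c1ccco1)C(=C)CCC=C(C)C
F11 | step 18 | 9-vinyl decalin (C1–OTBS, C6–OPMB, C7–OMOM, C8–OH) | C=C1CC[C@@H](O[Si](C)(C)C(C)(C)C)[C@H]2[C@@]1(C)[C@@H](OCc1ccc(OC)cc1)[C@H](OCOC)[C@](C)(O)[C@]2(C)C=C
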